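The flavonol is disconnected through ring A. Ring C comes ready-made from kojic acid as a 2-aryl-3-oxy-4-pyranone that already holds O1, C2, O3, C4=O, C4a and C8a, and the four carbons C5–C8 are added in one operation: a diazoacetyl group on C8a is turned by light into a ketene, which takes up a silyloxyacetylene and closes onto C4a. The step exploits the C4a(H)=C8a double bond of ring C as the terminus of the ring closure and the meta relationship of O5 and O7 on ring A, which matches the oxygen pattern of ketene plus ynol ether. The precursor is a MOM- and benzyl-protected 2-aryl-6-(diazoacetyl)pyranone.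

Key step: step 10

Assumption: the sulfate half-esters 24, 25 and 26 are drawn and listed as neutral hydrogen sulfates. They would be handled as sodium or tetrabutylammonium salts, and the acid form of 26 would be released by cold cation exchange directly after step 14. The target has no stereocentre.

**Ring B building block**

Step 1
Reactants: 1 2-(benzyloxy)phenol
Product: 2 2-(benzyloxy)-4-bromophenol
Conditions: NBS (1.0 equiv), MeCN, 0 → 25 °C
Reagents that add atoms: N-bromosuccinimide, O=C1CCC(=O)N1Br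
Why: Electrophilic aromatic bromination is directed para to the free hydroxyl, the strongest donor on the ring, which fixes the later 3'-O-benzyl/4'-O pattern.

Step 2
Reactants: 2 2-(benzyloxy)-4-bromophenol
Product: 3 2-(benzyloxy)-4-bromo-1-(methoxymethoxy)benzene
Conditions: NaH, MOMCl, THF–DMF, 0 °C
Reagents that add atoms: chloromethyl methyl ether, COCCl
Why: Williamson-type O-alkylation of the sodium phenoxide with the reactive α-chloro ether (MOM protection).

Step 3
Reactants: 3 2-(benzyloxy)-4-bromo-1-(methoxymethoxy)benzene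
Product: 4 2-[3-(benzyloxy)-4-(methoxymethoxy)phenyl]-4,4,5,5-tetramethyl-1,3,2-dioxaborolane
Conditions: B2pin2, Pd(dppf)Cl2 (3 mol %), KOAc, 1,4-dioxane, 90 °C
Reagents that add atoms: bis(pinacolato)diboron, CC1(C)OB(OC1(C)C)B1OC(C)(C)C(C)(C)O1
Why: Miyaura borylation of an aryl bromide; the MOM and benzyl ethers are inert to zerovalent palladium and KOAc.

**Ring C and the diazo ketone**

Step 4
Reactants: 5 kojic acid
Product: 6 2-bromo-3-hydroxy-6-(hydroxymethyl)-4H-pyran-4-one (6-bromokojic acid)
Conditions: NBS (1.0 equiv), MeCN–H2O, 0 → 25 °C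
Reagents that add atoms: N-bromosuccinimide, O=C1CCC(=O)N1Br
Why: Electrophilic bromination of the enol; C6 of kojic acid is the β-carbon of the C5 enol, the position at which kojic acid takes up electrophiles.

Step 5
Reactants: 6 2-bromo-3-hydroxy-6-(hydroxymethyl)-4H-pyran-4-one
Product: 7 2-bromo-6-(hydroxymethyl)-3-(methoxymethoxy)-4H-pyran-4-one
Conditions: MOMCl (1.1 equiv), K2CO3, acetone, 0 → 25 °C
Reagents that add atoms: chloromethyl methyl ether, COCCl
Why: Chemoselective O-alkylation, since carbonate deprotonates only the acidic enolic hydroxyl (a vinylogous acid) and leaves the primary alcohol free.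

Step 6
Reactants: 7 2-bromo-6-(hydroxymethyl)-3-(methoxymethoxy)-4H-pyran-4-one; 4 2-[3-(benzyloxy)-4-(methoxymethoxy)phenyl]-4,4,5,5-tetramethyl-1,3,2-dioxaborolane
Product: 8 2-[3-(benzyloxy)-4-(methoxymethoxy)phenyl]-6-(hydroxymethyl)-3-(methoxymethoxy)-4H-pyran-4-one
Conditions: Pd(dppf)Cl2 (5 mol %), K3PO4, 1,4-dioxane–H2O, 70 °C
Reagents that add atoms: none
Why: Suzuki–Miyaura coupling; the C–Br bond next to the ring oxygen is a vinylogous acyl bromide that undergoes oxidative addition readily, and the free alcohol is tolerated.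

Step 7
Reactants: 8 2-[3-(benzyloxy)-4-(methoxymethoxy)phenyl]-6-(hydroxymethyl)-3-(methoxymethoxy)-4H-pyran-4-one
Product: 10 6-[3-(benzyloxy)-4-(methoxymethoxy)phenyl]-5-(methoxymethoxy)-4-oxo-4H-pyran-2-carboxylic acid, via pyranone-2-carbaldehyde 9 (not isolated)
Conditions: TEMPO (20 mol %), PhI(OAc)2 (2.2 equiv), MeCN–H2O (1:1), 25 °C
Reagents that add atoms: water, O
Why: TEMPO/PhI(OAc)2 oxidation in wet acetonitrile takes the activated primary alcohol through the aldehyde hydrate to the acid under nearly neutral conditions that spare both MOM acetals and the electron-rich arene.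

Step 8
Reactants: 10 6-[3-(benzyloxy)-4-(methoxymethoxy)phenyl]-5-(methoxymethoxy)-4-oxo-4H-pyran-2-carboxylic acid
Product: 12 2-[3-(benzyloxy)-4-(methoxymethoxy)phenyl]-6-(diazoacetyl)-3-(methoxymethoxy)-4H-pyran-4-one, via mixed carbonic anhydride 11 (not isolated)
Conditions: i-BuOCOCl, N-methylmorpholine, THF, −15 °C; then CH2N2, Et2O, −15 → 0 °C
Reagents that add atoms: diazomethane, C=[N+]=[N-]
Why: Acylation of diazomethane by a mixed carbonic anhydride (first stage of the Arndt–Eistert sequence); no HCl is generated, so the MOM ethers survive.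

**Alkyne partner**

Step 9
Reactants: 13 acetylene; 14 triisopropylsilyl trifluoromethanesulfonate
Product: 17 (triisopropylsilyloxy)acetylene, via lithium acetylide 15 (not isolated), via lithium ethynolate 16 (not isolated)
Conditions: n-BuLi, THF, −78 °C; LiOOt-Bu (from t-BuOOH and LiN(SiMe3)2), −78 → −10 °C; then 14, −78 → 0 °C
Reagents that add atoms: tert-butyl hydroperoxide, CC(C)(C)OO
Why: Oxidation of a lithium acetylide to the lithium ynolate by lithium tert-butyl peroxide, then O-silylation, the bulky triisopropylsilyl triflate reacting at oxygen and not at carbon.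

**Key step**

Step 10
Reactants: 12 2-[3-(benzyloxy)-4-(methoxymethoxy)phenyl]-6-(diazoacetyl)-3-(methoxymethoxy)-4H-pyran-4-one; 17 (triisopropylsilyloxy)acetylene
Product: 22 2-[3-(benzyloxy)-4-(methoxymethoxy)phenyl]-5-hydroxy-3-(methoxymethoxy)-7-(triisopropylsilyloxy)-4H-chromen-4-one, via pyranonyl ketene 18 (not isolated), via siloxycyclobutenone 19 (not isolated), via dienylketene 20 (not isolated), via keto tautomer 21 (not isolated)
Conditions: hν (blue LEDs, 440 nm), 17 (2.5 equiv), ClCH2CH2Cl, 25 °C; then 80 °C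
Reagents that add atoms: none
Why: Blue light excites only the diazo ketone, whose Wolff rearrangement moves C8a from the acyl carbon to the former diazo carbon (C8) and gives ketene 18; this adds [2+2] to the siloxyalkyne to form cyclobutenone 19 (bonds C5–C6 and C7–C8), and on warming reversible conrotatory 4π opening delivers dienylketene 20. Ring A is then closed by thermal disrotatory 6π electrocyclisation of C5 onto C4a across C5=C6–C7=C8–C8a=C4a, and dienone 21 enolises to the aromatic, hydrogen-bonded 5-phenol. The closest known reaction type is the photochemical Danheiser benzannulation of unsaturated and heteroaryl diazo ketones with siloxyalkynes. No stereocentre is created in the product, since C8 in 19 and C4a in 21 are only transient. The step needs regiocontrol in the cycloaddition, which the polarity of the partners secures: the electrophilic ketene carbonyl carbon bonds to the nucleophilic CH terminus of the ynol ether, so that oxygen ends up at C7, meta to the 5-OH. The site of ring closure is unambiguous because the other neighbour of C8a is the ring oxygen O1.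

**Endgame**

Step 11
Reactants: 22 2-[3-(benzyloxy)-4-(methoxymethoxy)phenyl]-5-hydroxy-3-(methoxymethoxy)-7-(triisopropylsilyloxy)-4H-chromen-4-one
Product: 23 2-[3-(benzyloxy)-4-hydroxyphenyl]-3,5-dihydroxy-7-(triisopropylsilyloxy)-4H-chromen-4-one
Conditions: HCl (1.25 M in MeOH), THF, 40 °C
Reagents that add atoms: none
Why: Acid-catalysed transacetalisation to methanol cleaves both MOM ethers, while the aryl triisopropylsilyl ether and the benzyl ether are stable to dilute methanolic HCl.

Step 12
Reactants: 23 2-[3-(benzyloxy)-4-hydroxyphenyl]-3,5-dihydroxy-7-(triisopropylsilyloxy)-4H-chromen-4-one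
Product: 24 2-[3-(benzyloxy)-4-(sulfooxy)phenyl]-5-hydroxy-7-(triisopropylsilyloxy)-4-oxo-4H-chromen-3-yl hydrogen sulfate
Conditions: SO3·pyridine (8 equiv), pyridine, 25 → 40 °C; then aq. NaHCO3
Reagents that add atoms: sulfur trioxide–pyridine complex, O=S(=O)([O-])[n+]1ccccc1
Why: O-Sulfation with an amine–SO3 complex; 3-OH and 4'-OH react, whereas 5-OH, held in a hydrogen bond to C4=O, is the least reactive hydroxyl of a flavonol and should stay free.

Step 13
Reactants: 24 2-[3-(benzyloxy)-4-(sulfooxy)phenyl]-5-hydroxy-7-(triisopropylsilyloxy)-4-oxo-4H-chromen-3-yl hydrogen sulfate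
Product: 25 2-[3-(benzyloxy)-4-(sulfooxy)phenyl]-5,7-dihydroxy-4-oxo-4H-chromen-3-yl hydrogen sulfate (3'-O-benzylquercetin 3,4'-bissulfate)
Conditions: Bu4NF, AcOH (1:1), THF–DMF, 0 °C
Reagents that add atoms: none
Why: Fluoride-induced cleavage of the aryl silyl ether, buffered with acetic acid; sulfate monoester anions are inert to fluoride.

Step 14
Reactants: 25 2-[3-(benzyloxy)-4-(sulfooxy)phenyl]-5,7-dihydroxy-4-oxo-4H-chromen-3-yl hydrogen sulfate
Product: 26 quercetin 3,4'-bissulfate
Conditions: H2 (1 atm), 10% Pd/C, MeOH, 25 °C; then cation exchange resin (H+ form), 0 °C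
Reagents that add atoms: none
Why: Hydrogenolysis of the benzyl aryl ether over palladium; aryl sulfate salts and the C2=C3 bond of the flavone are stable under 1 atm of hydrogen at room temperature.

**Compound list**

1 | 2-(benzyloxy)phenol | Oc1ccccc1OCc1ccccc1 | starting material
2 | 2-(benzyloxy)-4-bromophenol | Oc1ccc(Br)cc1OCc1ccccc1 | intermediate
3 | 2-(benzyloxy)-4-bromo-1-(methoxymethoxy)benzene | COCOc1ccc(Br)cc1OCc1ccccc1 | intermediate
4 | 2-[3-(benzyloxy)-4-(methoxymethoxy)phenyl]-4,4,5,5-tetramethyl-1,3,2-dioxaborolane | COCOc1ccc(B2OC(C)(C)C(C)(C)O2)cc1OCc1ccccc1 | intermediate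
5 | kojic acid | OCc1cc(=O)c(O)co1 | starting material
6 | 2-bromo-3-hydroxy-6-(hydroxymethyl)-4H-pyran-4-one | OCc1cc(=O)c(O)c(Br)o1 | intermediate
7 | 2-bromo-6-(hydroxymethyl)-3-(methoxymethoxy)-4H-pyran-4-one | OCc1cc(=O)c(OCOC)c(Br)o1 | intermediate
8 | 2-[3-(benzyloxy)-4-(methoxymethoxy)phenyl]-6-(hydroxymethyl)-3-(methoxymethoxy)-4H-pyran-4-one | OCc1cc(=O)c(OCOC)c(-c2ccc(OCOC)c(OCc3ccccc3)c2)o1 | intermediate
9 | 6-[3-(benzyloxy)-4-(methoxymethoxy)phenyl]-5-(methoxymethoxy)-4-oxo-4H-pyran-2-carbaldehyde (not isolated) | O=Cc1cc(=O)c(OCOC)c(-c2ccc(OCOC)c(OCc3ccccc3)c2)o1 | intermediate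
10 | 6-[3-(benzyloxy)-4-(methoxymethoxy)phenyl]-5-(methoxymethoxy)-4-oxo-4H-pyran-2-carboxylic acid | OC(=O)c1cc(=O)c(OCOC)c(-c2ccc(OCOC)c(OCc3ccccc3)c2)o1 | intermediate
11 | isobutyl carbonic anhydride of acid 10 (not isolated) | CC(C)COC(=O)OC(=O)c1cc(=O)c(OCOC)c(-c2ccc(OCOC)c(OCc3ccccc3)c2)o1 | intermediate
12 | 2-[3-(benzyloxy)-4-(methoxymethoxy)phenyl]-6-(diazoacetyl)-3-(methoxymethoxy)-4H-pyran-4-one | [N-]=[N+]=CC(=O)c1cc(=O)c(OCOC)c(-c2ccc(OCOC)c(OCc3ccccc3)c2)o1 | intermediate
13 | acetylene | C#C | starting material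
14 | triisopropylsilyl trifluoromethanesulfonate | CC(C)[Si](OS(=O)(=O)C(F)(F)F)(C(C)C)C(C)C | starting material
15 | lithium acetylide (not isolated) | [Li]C#C | intermediate
16 | lithium ethynolate (not isolated) | [Li]OC#C | intermediate
17 | (triisopropylsilyloxy)acetylene | C#CO[Si](C(C)C)(C(C)C)C(C)C | intermediate
18 | 2-[3-(benzyloxy)-4-(methoxymethoxy)phenyl]-3-(methoxymethoxy)-6-(2-oxoethenyl)-4H-pyran-4-one, the pyranonyl ketene (not isolated) | O=C=Cc1cc(=O)c(OCOC)c(-c2ccc(OCOC)c(OCc3ccccc3)c2)o1 | intermediate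
19 | 4-(pyranon-6-yl)-3-(triisopropylsilyloxy)cyclobut-2-en-1-one, racemic (not isolated) | O=C1C=C(O[Si](C(C)C)(C(C)C)C(C)C)C1c1cc(=O)c(OCOC)c(-c2ccc(OCOC)c(OCc3ccccc3)c2)o1 | intermediate
20 | 4-(pyranon-6-yl)-3-(triisopropylsilyloxy)buta-1,3-dien-1-one, the dienylketene with C6 and C8a cis (not isolated) | O=C=C/C(O[Si](C(C)C)(C(C)C)C(C)C)=C\c1cc(=O)c(OCOC)c(-c2ccc(OCOC)c(OCc3ccccc3)c2)o1 | intermediate
21 | 2-[3-(benzyloxy)-4-(methoxymethoxy)phenyl]-3-(methoxymethoxy)-7-(triisopropylsilyloxy)-4aH-chromene-4,5-dione, racemic keto tautomer (not isolated) | O=C1C=C(O[Si](C(C)C)(C(C)C)C(C)C)C=C2OC(-c3ccc(OCOC)c(OCc4ccccc4)c3)=C(OCOC)C(=O)C12 | intermediate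
22 | 2-[3-(benzyloxy)-4-(methoxymethoxy)phenyl]-5-hydroxy-3-(methoxymethoxy)-7-(triisopropylsilyloxy)-4H-chromen-4-one | O=c1c(OCOC)c(-c2ccc(OCOC)c(OCc3ccccc3)c2)oc2cc(O[Si](C(C)C)(C(C)C)C(C)C)cc(O)c12 | intermediate
23 | 2-[3-(benzyloxy)-4-hydroxyphenyl]-3,5-dihydroxy-7-(triisopropylsilyloxy)-4H-chromen-4-one | O=c1c(O)c(-c2ccc(O)c(OCc3ccccc3)c2)oc2cc(O[Si](C(C)C)(C(C)C)C(C)C)cc(O)c12 | intermediate
24 | 2-[3-(benzyloxy)-4-(sulfooxy)phenyl]-5-hydroxy-7-(triisopropylsilyloxy)-4-oxo-4H-chromen-3-yl hydrogen sulfate | O=c1c(OS(=O)(=O)O)c(-c2ccc(OS(=O)(=O)O)c(OCc3ccccc3)c2)oc2cc(O[Si](C(C)C)(C(C)C)C(C)C)cc(O)c12 | intermediate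
25 | 2-[3-(benzyloxy)-4-(sulfooxy)phenyl]-5,7-dihydroxy-4-oxo-4H-chromen-3-yl hydrogen sulfate | O=c1c(OS(=O)(=O)O)c(-c2ccc(OS(=O)(=O)O)c(OCc3ccccc3)c2)oc2cc(O)cc(O)c12 | intermediate
26 | quercetin 3,4'-bissulfate | O=c1c(OS(=O)(=O)O)c(-c2ccc(OS(=O)(=O)O)c(O)c2)oc2cc(O)cc(O)c12 | target

**Step count**

Total steps: 14. Longest linear sequence: 11 steps (steps 1–3, 6–8 and 10–14).

**Steps most likely to fail**

Step 10. The light may be absorbed unproductively, the pyranone and flavone chromophores may enter photoreactions of their own, and the photogenerated ketene may be lost to dimerisation before it meets the alkyne. The fallback generates the same ketene in the dark; it sets out from 12 and comes back at 22. Silver-promoted Wolff rearrangement of 12 in aqueous dioxane (PhCO2Ag, Et3N; Arndt–Eistert homologation) would give {6-[3-(benzyloxy)-4-(methoxymethoxy)phenyl]-5-(methoxymethoxy)-4-oxo-4H-pyran-2-yl}acetic acid F1. 1-Chloro-N,N,2-trimethylprop-1-en-1-amine in CH2Cl2 would convert it under neutral conditions into the corresponding acetyl chloride F2. Slow addition of Et3N to F2 and 17 would form ketene 18 by dehydrochlorination and cyclobutenone 19 by [2+2] cycloaddition. Heating to 80 °C should carry 19 through 20 and 21 to 22.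

Step 9. Monolithium acetylide may disproportionate to the insoluble dilithium species while the mixture is warmed for the oxidation, and the small, volatile product may be lost on isolation. The fallback uses a silyl-capped alkyne and removes the cap later; it sets out from 12 and comes back at 23. The oxidation–silylation sequence of step 9, applied to lithium (trimethylsilyl)acetylide (stable at 0 °C, from commercial (trimethylsilyl)acetylene), should give 1-(triisopropylsilyloxy)-2-(trimethylsilyl)acetylene F3. Irradiation of 12 with F3 under the conditions of step 10 should give, with the same regiochemistry, 2-[3-(benzyloxy)-4-(methoxymethoxy)phenyl]-5-hydroxy-3-(methoxymethoxy)-7-(triisopropylsilyloxy)-6-(trimethylsilyl)-4H-chromen-4-one F4. The acid treatment of step 11, with trifluoroacetic acid added if needed, would remove both MOM groups and, by ipso-protodesilylation of the electron-rich ring A, the C6 silyl group, to give 23.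

Step 12. Sulfation of the hindered, hydrogen-bonded 3-OH may stay incomplete, the 7-silyl ether may be lost under the reaction conditions and be followed by oversulfation, and the ionic product is hard to purify. The fallback carries the sulfates as neutral diesters; it sets out from 23 and comes back at 26. 2,2,2-Trichloroethyl chlorosulfate with Et3N and DMAP in THF should give the bis(2,2,2-trichloroethyl sulfate) diester of 23, F5, which can be purified on silica. Transfer hydrogenolysis (10% Pd/C, HCO2NH4, MeOH) would cleave both trichloroethyl groups reductively and remove the benzyl ether, giving the 7-O-triisopropylsilyl ether of quercetin 3,4'-bissulfate, F6. Bu4NF/AcOH as in step 13 would then give 26.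

**Further compounds**

F1 | step 10 | {6-[3-(benzyloxy)-4-(methoxymethoxy)phenyl]-5-(methoxymethoxy)-4-oxo-4H-pyran-2-yl}acetic acid | OC(=O)Cc1cc(=O)c(OCOC)c(-c2ccc(OCOC)c(OCc3ccccc3)c2)o1
F2 | step 10 | {6-[3-(benzyloxy)-4-(methoxymethoxy)phenyl]-5-(methoxymethoxy)-4-oxo-4H-pyran-2-yl}acetyl chloride | ClC(=O)Cc1cc(=O)c(OCOC)c(-c2ccc(OCOC)c(OCc3ccccc3)c2)o1
F3 | step 9 | 1-(triisopropylsilyloxy)-2-(trimethylsilyl)acetylene | C[Si](C)(C)C#CO[Si](C(C)C)(C(C)C)C(C)C
F4 | step 9 | 2-[3-(benzyloxy)-4-(methoxymethoxy)phenyl]-5-hydroxy-3-(methoxymethoxy)-7-(triisopropylsilyloxy)-6-(trimethylsilyl)-4H-chromen-4-one | O=c1c(OCOC)c(-c2ccc(OCOC)c(OCc3ccccc3)c2)oc2cc(O[Si](C(C)C)(C(C)C)C(C)C)c([Si](C)(C)C)c(O)c12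
F5 | step 12 | 2-[3-(benzyloxy)-4-{[(2,2,2-trichloroethoxy)sulfonyl]oxy}phenyl]-5-hydroxy-7-(triisopropylsilyloxy)-4-oxo-4H-chromen-3-yl 2,2,2-trichloroethyl sulfate | O=c1c(OS(=O)(=O)OCC(Cl)(Cl)Cl)c(-c2ccc(OS(=O)(=O)OCC(Cl)(Cl)Cl)c(OCc3ccccc3)c2)oc2cc(O[Si](C(C)C)(C(C)C)C(C)C)cc(O)c12
F6 | step 12 | 5-hydroxy-2-[3-hydroxy-4-(sulfooxy)phenyl]-7-(triisopropylsilyloxy)-4-oxo-4H-chromen-3-yl hydrogen sulfate | O=c1c(OS(=O)(=O)O)c(-c2ccc(OS(=O)(=O)O)c(O)c2)oc2cc(O[Si](C(C)C)(C(C)C)C(C)C)cc(O)c12
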